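**Retrosynthetic overview**
- The target is reached by global hydrogenolysis of a tris(benzyl ether) diaryl carbinol, itself made by adding a 4-(benzyloxy)phenyl Grignard reagent to a 2,6-disubstituted 4-methoxybenzaldehyde. The benzylic CH2 is therefore a former carboxyl carbon.
- The aldehyde comes from a methyl β-resorcylate: methylation of the non-chelated 4-OH, benzylation of the chelated 2-OH, then ester reduction and re-oxidation.
- The resorcylate comes from a linear methyl 3,5,7-trioxononanoate by intramolecular aldol (C2 to C7) and aromatization. This builds the central benzene ring, the only ring formed; both outer rings are bought.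
- The triketo ester comes from the Weinreb amide of O-benzylated 3-(3-hydroxyphenyl)propanoic acid and the trianion of methyl 3,5-dioxohexanoate.
- Feature used: in the central ring the oxygens sit on C2 and C4 (meta), the phenethyl chain on C6 and the benzylic CH2 on C1 between C2–OH and C6. This is a folded tetraketide with the starter on C6 and the carboxyl carbon on C1.

Key step: step 4

Remark: the target has no stereocenter, axis or configured double bond, so "single enantiomer" is read as the one achiral compound. The only stereocenter on the route (in compound 15) is carried as a racemate and removed in step 10.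

**Step 1**
Reactants: 1 3-(3-hydroxyphenyl)propanoic acid
Product: 2 benzyl 3-[3-(benzyloxy)phenyl]propanoate
Conditions: BnBr (2.3 equiv), K2CO3 (3 equiv), DMF, 60 °C
Reagents that add atoms: benzyl bromide, BrCc1ccccc1
Why: Carbonate deprotonates both the acid and the phenol, and both oxygen nucleophiles should be benzylated in DMF (Williamson ether synthesis and SN2 carboxylate alkylation), so no selectivity between them is needed.

**Step 2**
Reactants: 2 benzyl 3-[3-(benzyloxy)phenyl]propanoate
Product: 3 3-[3-(benzyloxy)phenyl]-N-methoxy-N-methylpropanamide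
Conditions: MeNHOMe·HCl (1.5 equiv), iPrMgCl (3 equiv), THF, −20 → 0 °C
Reagents that add atoms: N,O-dimethylhydroxylamine hydrochloride, CNOC.Cl
Why: The chloromagnesium amide formed in the flask should displace benzyloxide from the ester at low temperature (direct ester aminolysis to a Weinreb amide), the aryl benzyl ether being inert.

**Step 3**
Reactants: 3 3-[3-(benzyloxy)phenyl]-N-methoxy-N-methylpropanamide; 4 methyl 3,5-dioxohexanoate
Product: 6 methyl 9-[3-(benzyloxy)phenyl]-3,5,7-trioxononanoate, via trilithium trianion of methyl 3,5-dioxohexanoate 5 (not isolated)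
Conditions: 4 (2 equiv), LDA (6.2 equiv), THF, 0 °C; then 3, −78 → 0 °C; inverse quench into cold 1 M HCl; crude 6 taken on at once
Reagents that add atoms: none
Why: Three equivalents of LDA should convert 4 into its trianion, whose terminal C6 carbanion is the last formed and most nucleophilic site, and its addition to the N-methoxy-N-methyl amide gives a chelated tetrahedral adduct that releases the C7 ketone only on acidic quench (Weinreb ketone synthesis with a polyanion), so over-addition is excluded.

**Step 4**
Reactants: 6 methyl 9-[3-(benzyloxy)phenyl]-3,5,7-trioxononanoate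
Product: 8 methyl 6-{2-[3-(benzyloxy)phenyl]ethyl}-2,4-dihydroxybenzoate, via cyclic aldol adduct 7 (not isolated)
Conditions: K2CO3 (2 equiv), MeOH, 0 °C → rt; then HCl/MeOH to pH 1–2, rt
Reagents that add atoms: none
Why: Carbonate in methanol ionizes the polycarbonyl chain, and the carbanion at C2, flanked by the ester and the C3 ketone, adds to the C7 ketone carbonyl in an intramolecular aldol reaction that forms the C2–C7 bond and gives the cyclic β-hydroxy diketone 7. Loss of water (E1cB, completed on acidification) and enolization of the C3 and C5 carbonyls then give the benzene ring, in which C3 and C5 are the phenol carbons, C7 carries the phenethyl chain and C2 carries the ester. The closest known reaction type is the base-mediated aromatization of 3,5,7-triketo esters to β-resorcylates, the laboratory counterpart of polyketide aldol folding. The one ring closed is the central six-membered carbocycle, in a 6-exo-trig mode that is allowed for the enolate in both resonance forms (enolexo through the ester enolate, enolendo through the C3 enolate). No stereocenter has to be controlled, because the two stereocenters of 7 are erased on aromatization. The step needs the C2-to-C7 aldol to win over Claisen closure (C6 to C1, leading to an acylphloroglucinol), over the alternative aldol (C8 to C3) and over O-cyclization to pyrones; a weak base in a protic solvent should secure this, since only the doubly activated methylenes are ionized (C8 is not), methoxide expulsion from the ester is not driven, ester exchange in methanol is degenerate, and irreversible aromatization pulls the reversible aldol forward.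

**Step 5**
Reactants: 8 methyl 6-{2-[3-(benzyloxy)phenyl]ethyl}-2,4-dihydroxybenzoate
Product: 9 methyl 6-{2-[3-(benzyloxy)phenyl]ethyl}-2-hydroxy-4-methoxybenzoate
Conditions: MeI (1.1 equiv), K2CO3 (1.1 equiv), acetone, rt
Reagents that add atoms: iodomethane, CI
Why: The 2-OH is held in a hydrogen bond to the ester carbonyl and is the less acidic phenol, so one equivalent of base and MeI should alkylate only the 4-OH para to the ester (regioselective Williamson ether synthesis, as is usual for 2,4-dihydroxybenzoates).

**Step 6**
Reactants: 9 methyl 6-{2-[3-(benzyloxy)phenyl]ethyl}-2-hydroxy-4-methoxybenzoate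
Product: 10 methyl 2-(benzyloxy)-6-{2-[3-(benzyloxy)phenyl]ethyl}-4-methoxybenzoate
Conditions: BnBr (1.5 equiv), K2CO3 (2 equiv), DMF, 60 °C
Reagents that add atoms: benzyl bromide, BrCc1ccccc1
Why: With the 4-OH capped, the chelated 2-OH should be alkylated by excess benzyl bromide in warm DMF (Williamson ether synthesis), which shuts off o-quinone methide chemistry in the reduction, oxidation and addition steps that follow.

**Step 7**
Reactants: 10 methyl 2-(benzyloxy)-6-{2-[3-(benzyloxy)phenyl]ethyl}-4-methoxybenzoate
Product: 11 [2-(benzyloxy)-6-{2-[3-(benzyloxy)phenyl]ethyl}-4-methoxyphenyl]methanol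
Conditions: LiAlH4, THF, 0 °C → rt; aqueous NaOH work-up
Reagents that add atoms: none
Why: LiAlH4 should reduce the hindered aryl ester to the primary benzylic alcohol (hydride reduction of an ester), while methyl and benzyl aryl ethers are inert.

**Step 8**
Reactants: 11 [2-(benzyloxy)-6-{2-[3-(benzyloxy)phenyl]ethyl}-4-methoxyphenyl]methanol
Product: 12 2-(benzyloxy)-6-{2-[3-(benzyloxy)phenyl]ethyl}-4-methoxybenzaldehyde
Conditions: activated MnO2 (10 equiv), CH2Cl2, rt
Reagents that add atoms: none
Why: Activated MnO2 oxidizes benzylic alcohols to aldehydes under neutral conditions (heterogeneous benzylic oxidation) and should stop at the aldehyde without touching the benzyl ether or bibenzyl CH2 groups.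

**Step 9**
Reactants: 12 2-(benzyloxy)-6-{2-[3-(benzyloxy)phenyl]ethyl}-4-methoxybenzaldehyde; 13 4-(benzyloxy)bromobenzene
Product: 15 rac-[2-(benzyloxy)-6-{2-[3-(benzyloxy)phenyl]ethyl}-4-methoxyphenyl][4-(benzyloxy)phenyl]methanol, via 4-(benzyloxy)phenylmagnesium bromide 14 (not isolated)
Conditions: 13, Mg, THF, reflux; then 12, THF, 0 °C → rt; aq. NH4Cl
Reagents that add atoms: none
Why: The aryl Grignard reagent formed from 13 should add to the non-enolizable aldehyde (Grignard 1,2-addition) to give the diaryl carbinol as a racemate, which is acceptable because this stereocenter is removed in step 10.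

**Step 10**
Reactants: 15 rac-[2-(benzyloxy)-6-{2-[3-(benzyloxy)phenyl]ethyl}-4-methoxyphenyl][4-(benzyloxy)phenyl]methanol
Product: 16 IN1159, 2-[(4-hydroxyphenyl)methyl]-3-[2-(3-hydroxyphenyl)ethyl]-5-methoxyphenol
Conditions: H2 (1 atm), 10% Pd/C, EtOAc–AcOH, rt
Reagents that add atoms: none
Why: Pd-catalysed hydrogenolysis should cleave the three O-benzyl ethers and, helped by acetic acid, the doubly benzylic electron-rich C–OH bond (benzylic hydrogenolysis), leaving the achiral target with its methyl ether intact.

**Compound list**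
1 | 3-(3-hydroxyphenyl)propanoic acid | O=C(O)CCc1cccc(O)c1 | starting material
2 | benzyl 3-[3-(benzyloxy)phenyl]propanoate | O=C(OCc1ccccc1)CCc1cccc(OCc2ccccc2)c1 | intermediate
3 | 3-[3-(benzyloxy)phenyl]-N-methoxy-N-methylpropanamide | CON(C)C(=O)CCc1cccc(OCc2ccccc2)c1 | intermediate
4 | methyl 3,5-dioxohexanoate | COC(=O)CC(=O)CC(C)=O | starting material
5 | trilithium trianion of methyl 3,5-dioxohexanoate (not isolated) | [Li+].[Li+].[Li+].COC(=O)[CH-]C(=O)[CH-]C(=O)[CH2-] | intermediate
6 | methyl 9-[3-(benzyloxy)phenyl]-3,5,7-trioxononanoate (keto/enol tautomer mixture) | COC(=O)CC(=O)CC(=O)CC(=O)CCc1cccc(OCc2ccccc2)c1 | intermediate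
7 | methyl 2-{2-[3-(benzyloxy)phenyl]ethyl}-2-hydroxy-4,6-dioxocyclohexane-1-carboxylate (not isolated; stereoisomer and tautomer mixture) | COC(=O)C1C(=O)CC(=O)CC1(O)CCc1cccc(OCc2ccccc2)c1 | intermediate
8 | methyl 6-{2-[3-(benzyloxy)phenyl]ethyl}-2,4-dihydroxybenzoate | COC(=O)c1c(O)cc(O)cc1CCc1cccc(OCc2ccccc2)c1 | intermediate
9 | methyl 6-{2-[3-(benzyloxy)phenyl]ethyl}-2-hydroxy-4-methoxybenzoate | COC(=O)c1c(O)cc(OC)cc1CCc1cccc(OCc2ccccc2)c1 | intermediate
10 | methyl 2-(benzyloxy)-6-{2-[3-(benzyloxy)phenyl]ethyl}-4-methoxybenzoate | COC(=O)c1c(OCc2ccccc2)cc(OC)cc1CCc1cccc(OCc2ccccc2)c1 | intermediate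
11 | [2-(benzyloxy)-6-{2-[3-(benzyloxy)phenyl]ethyl}-4-methoxyphenyl]methanol | OCc1c(OCc2ccccc2)cc(OC)cc1CCc1cccc(OCc2ccccc2)c1 | intermediate
12 | 2-(benzyloxy)-6-{2-[3-(benzyloxy)phenyl]ethyl}-4-methoxybenzaldehyde | O=Cc1c(OCc2ccccc2)cc(OC)cc1CCc1cccc(OCc2ccccc2)c1 | intermediate
13 | 4-(benzyloxy)bromobenzene | Brc1ccc(OCc2ccccc2)cc1 | starting material
14 | 4-(benzyloxy)phenylmagnesium bromide (not isolated) | Br[Mg]c1ccc(OCc2ccccc2)cc1 | intermediate
15 | rac-[2-(benzyloxy)-6-{2-[3-(benzyloxy)phenyl]ethyl}-4-methoxyphenyl][4-(benzyloxy)phenyl]methanol (racemate) | OC(c1ccc(OCc2ccccc2)cc1)c1c(OCc2ccccc2)cc(OC)cc1CCc1cccc(OCc2ccccc2)c1 | intermediate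
16 | IN1159, 2-[(4-hydroxyphenyl)methyl]-3-[2-(3-hydroxyphenyl)ethyl]-5-methoxyphenol (achiral) | COc1cc(O)c(Cc2ccc(O)cc2)c(CCc2cccc(O)c2)c1 | target

**Step count**
Total steps: 10. Longest linear sequence: 10 steps (1 to 16); the Grignard reagent from 13 is made and used within step 9.

**Steps most likely to fail**

Step 3. The trianion is strongly basic, so proton transfer from the α-CH2 of the amide may compete with C-acylation, and the polycarbonyl product may cyclize without control during the quench. The fallback sets out from 3 and comes back at 6, and builds the chain with a dianion in which the ester end is masked. 2,2,6-Trimethyl-4H-1,3-dioxin-4-one is acetylated at its 6-methyl group (LiHMDS, THF, −78 °C; acetyl chloride) to give 2,2-dimethyl-6-(2-oxopropyl)-4H-1,3-dioxin-4-one F1. The dianion of F1 (LDA, 2 equiv, THF, −78 °C) is acylated at its terminal carbon by 3 to give 6-{6-[3-(benzyloxy)phenyl]-2,4-dioxohexyl}-2,2-dimethyl-4H-1,3-dioxin-4-one F2. Heating F2 in toluene with methanol (110 °C) expels acetone by retro-[4+2] to give the acylketene 9-[3-(benzyloxy)phenyl]non-1-ene-1,3,5,7-tetrone F3, which methanol traps to give 6.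

Step 4. Chemoselectivity may be lost, with Claisen closure or O-cyclization to pyrones competing with the aldol, or dehydration may stall. The fallback sets out from 3 and comes back at 8, and makes the same ring by a Michael–Dieckmann annulation followed by oxidative aromatization. Reduction of 3 (DIBAL-H, THF, −78 °C) gives 3-[3-(benzyloxy)phenyl]propanal F4. Wittig reaction with 1-(triphenylphosphoranylidene)propan-2-one (toluene, 80 °C) gives (E)-6-[3-(benzyloxy)phenyl]hex-3-en-2-one F5. Dimethyl malonate with NaOMe in refluxing MeOH adds in Michael fashion to give dimethyl 2-{1-[3-(benzyloxy)phenyl]-5-oxohexan-3-yl}propanedioate F6, which closes in the same pot by Claisen condensation to methyl 6-{2-[3-(benzyloxy)phenyl]ethyl}-2-hydroxy-4-oxocyclohex-2-ene-1-carboxylate F7. Bromination–dehydrobromination of F7 (Br2, DMF, 0 → 80 °C) gives 8.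

Step 10. The C–O bond of the carbinol may be cleaved incompletely, or ring saturation may set in on forcing. The fallback sets out from 15 and comes back at 16, and separates the two tasks. Ionic deoxygenation (Et3SiH, TFA, CH2Cl2, 0 °C) through the stabilized diarylmethyl cation gives 1-(benzyloxy)-2-[4-(benzyloxy)benzyl]-3-{2-[3-(benzyloxy)phenyl]ethyl}-5-methoxybenzene F8. Plain debenzylation of F8 (H2, Pd/C, EtOAc–EtOH, rt) then gives 16.

**Further compounds**
F1 | step 3 | 2,2-dimethyl-6-(2-oxopropyl)-4H-1,3-dioxin-4-one | CC(=O)CC1=CC(=O)OC(C)(C)O1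
F2 | step 3 | 6-{6-[3-(benzyloxy)phenyl]-2,4-dioxohexyl}-2,2-dimethyl-4H-1,3-dioxin-4-one | CC1(C)OC(=O)C=C(CC(=O)CC(=O)CCc2cccc(OCc3ccccc3)c2)O1
F3 | step 3 | 9-[3-(benzyloxy)phenyl]non-1-ene-1,3,5,7-tetrone (acylketene, not isolated) | O=C=CC(=O)CC(=O)CC(=O)CCc1cccc(OCc2ccccc2)c1
F4 | step 4 | 3-[3-(benzyloxy)phenyl]propanal | O=CCCc1cccc(OCc2ccccc2)c1
F5 | step 4 | (E)-6-[3-(benzyloxy)phenyl]hex-3-en-2-one | CC(=O)/C=C/CCc1cccc(OCc2ccccc2)c1
F6 | step 4 | dimethyl 2-{1-[3-(benzyloxy)phenyl]-5-oxohexan-3-yl}propanedioate (racemic, not isolated) | COC(=O)C(C(=O)OC)C(CCc1cccc(OCc2ccccc2)c1)CC(C)=O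
F7 | step 4 | methyl 6-{2-[3-(benzyloxy)phenyl]ethyl}-2-hydroxy-4-oxocyclohex-2-ene-1-carboxylate (racemic, C1 epimerizable) | COC(=O)C1C(O)=CC(=O)CC1CCc1cccc(OCc2ccccc2)c1
F8 | step 10 | 1-(benzyloxy)-2-[4-(benzyloxy)benzyl]-3-{2-[3-(benzyloxy)phenyl]ethyl}-5-methoxybenzene | COc1cc(OCc2ccccc2)c(Cc2ccc(OCc3ccccc3)cc2)c(CCc2cccc(OCc3ccccc3)c2)c1
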